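Everything rests on taking three C–Br bonds off the diaryl ether. C4 and C6 of ring B (the tribromophenol ring) lie para and ortho to its C1 hydroxyl, and C5' of ring A (the bromohydroxyphenoxy ring) lies para to the C2' oxygen, so one bromination of a preformed ether should install all three bromines at once. Only C3–Br of ring B, meta to the hydroxyl, has to arrive with a starting material. The precursor is 3-bromo-2-(2-methoxyphenoxy)phenol 5, its ring A oxygen capped as a methyl ether to steer bromine to C5'; SNAr and Baeyer–Villiger oxidation make it, and BBr3 demethylation finishes the route.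

Key step: step 3

Remark: the target has no stereocentre and the diaryl ether rotates freely, so nothing stereochemical has to be set. Ring B is numbered from its hydroxyl carbon (C1), ring A with primed numbers from the ether carbon (C1').

Step 1
Reactants: 1 2-methoxyphenol; 2 3-bromo-2-fluorobenzaldehyde
Product: 3 3-bromo-2-(2-methoxyphenoxy)benzaldehyde
Conditions: K2CO3, DMAc, 100 °C, N2
Reagents that add atoms: none
Why: Nucleophilic aromatic substitution (SNAr, addition–elimination), in which the phenoxide of 1 attacks the fluorine-bearing carbon of 2, activated by the ortho formyl group and inductively by the ortho bromine, while the bromine (meta to the formyl group and a far poorer SNAr leaving group) should stay in place.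

Step 2
Reactants: 3 3-bromo-2-(2-methoxyphenoxy)benzaldehyde
Product: 5 3-bromo-2-(2-methoxyphenoxy)phenol, via 3-bromo-2-(2-methoxyphenoxy)phenyl formate 4 (not isolated)
Conditions: mCPBA (1.5 equiv), CH2Cl2, rt; aq. Na2S2O3/NaHCO3 wash; then K2CO3 (0.2 equiv), MeOH, rt
Reagents that add atoms: mCPBA (3-chloroperoxybenzoic acid), OOC(=O)c1cccc(Cl)c1
Why: Baeyer–Villiger oxidation of an ortho-aryloxy benzaldehyde (Dakin-type outcome), in which the aryl group carrying the ortho ether oxygen should migrate in preference to hydride in the Criegee adduct to give formate 4, which mild methanolysis cleaves without touching the aryl bromide or either ether.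

Step 3
Reactants: 5 3-bromo-2-(2-methoxyphenoxy)phenol
Product: 8 3,4,6-tribromo-2-(5-bromo-2-methoxyphenoxy)phenol, via 3,4-dibromo-2-(2-methoxyphenoxy)phenol 6 (not isolated), via 3,4,6-tribromo-2-(2-methoxyphenoxy)phenol 7 (not isolated)
Conditions: Br2 (3.1 equiv), AcOH, rt to 40 °C; aq. NaHSO3 work-up
Reagents that add atoms: bromine, BrBr
Why: This is electrophilic aromatic substitution three times over: each bromine enters through an arenium ion stabilised by an oxygen lone pair, and loss of a proton restores the ring. The closest known reaction type is the ortho/para bromination of phenols and aryl methyl ethers with Br2 in acetic acid. On ring B the free C1 hydroxyl, the strongest donor present, should send bromine to C4 (para) and then to C6 (ortho), whereas C5, although para to the weaker and twisted aryloxy oxygen, is meta to the hydroxyl and ends up hemmed in between the C4 and C6 bromines, so it should stay unsubstituted. On ring A the C2' methoxy group outranks the diaryl ether oxygen, whose lone pair is shared with the by then electron-poor tribromophenol ring, so the third bromine should enter at C5' (para to methoxy) and not at C4', and the methyl cap keeps ring A from reacting like a free phenol at C3'. No ring is closed and no stereocentre is formed; the selectivity required is purely positional together with a stop after three substitutions, which the deactivation caused by each new bromine and the measured 3.1 equivalents of Br2 should secure. The order in which 6 and 7 are passed does not alter the outcome, because the three sites named are the only strongly activated ones.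

Step 4
Reactants: 8 3,4,6-tribromo-2-(5-bromo-2-methoxyphenoxy)phenol
Product: 10 3,4,6-tribromo-2-(5-bromo-2-hydroxyphenoxy)phenol, via bis(dibromoboryl) ether 9 (not isolated)
Conditions: BBr3 (3 equiv), CH2Cl2, −78 °C to rt; then H2O
Reagents that add atoms: none
Why: Lewis acid-mediated cleavage of an aryl methyl ether, in which BBr3 binds the methoxy oxygen and bromide removes the methyl group by SN2 attack to leave aryloxyboron dibromide 9, hydrolysed on quenching, while the diaryl ether (no sp3 carbon to attack) and the four aryl bromides should be inert.

Compound list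
1 | 2-methoxyphenol (guaiacol) | COc1ccccc1O | starting material
2 | 3-bromo-2-fluorobenzaldehyde | O=Cc1cccc(Br)c1F | starting material
3 | 3-bromo-2-(2-methoxyphenoxy)benzaldehyde | COc1ccccc1Oc1c(Br)cccc1C=O | intermediate
4 | 3-bromo-2-(2-methoxyphenoxy)phenyl formate (not isolated) | COc1ccccc1Oc1c(Br)cccc1OC=O | intermediate
5 | 3-bromo-2-(2-methoxyphenoxy)phenol | COc1ccccc1Oc1c(O)cccc1Br | intermediate
6 | 3,4-dibromo-2-(2-methoxyphenoxy)phenol (not isolated) | COc1ccccc1Oc1c(O)ccc(Br)c1Br | intermediate
7 | 3,4,6-tribromo-2-(2-methoxyphenoxy)phenol (not isolated) | COc1ccccc1Oc1c(O)c(Br)cc(Br)c1Br | intermediate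
8 | 3,4,6-tribromo-2-(5-bromo-2-methoxyphenoxy)phenol | COc1ccc(Br)cc1Oc1c(O)c(Br)cc(Br)c1Br | intermediate
9 | O,O'-bis(dibromoboryl) derivative of 10, each phenolic oxygen carrying a BBr2 group (not isolated) | BrB(Br)Oc1ccc(Br)cc1Oc1c(OB(Br)Br)c(Br)cc(Br)c1Br | intermediate
10 | 3,4,6-tribromo-2-(5-bromo-2-hydroxyphenoxy)phenol | Oc1ccc(Br)cc1Oc1c(O)c(Br)cc(Br)c1Br | target

Total step count: 4
Longest linear sequence: 4 steps (1 and 2 → 3 → 5 → 8 → 10)

Steps most likely to fail

Step 3. Positional control on ring A may be lost, with bromine entering para to the diaryl ether oxygen or twice on ring A. Alternatively the third substitution may stall, leaving mixtures of partly brominated ethers. Reversible ipso-bromination of the tribromophenol ring to a bromodienone may also occur; the bisulfite work-up is meant to undo it. The fallback takes the ring A bromine out of the key step. It sets out from 2, which is condensed with commercial 5-bromo-2-methoxyphenol (COc1ccc(Br)cc1O) in place of 1 (K2CO3, DMAc, 100 °C) to give 3-bromo-2-(5-bromo-2-methoxyphenoxy)benzaldehyde F1. Baeyer–Villiger oxidation with mCPBA in CH2Cl2 should give 3-bromo-2-(5-bromo-2-methoxyphenoxy)phenyl formate F2, which is methanolysed (K2CO3, MeOH) to 3-bromo-2-(5-bromo-2-methoxyphenoxy)phenol F3. Hydroxyl-directed dibromination of ring B alone (Br2, 2.05 equiv, AcOH, rt), passing through 3,4-dibromo-2-(5-bromo-2-methoxyphenoxy)phenol F4, returns to the route at 8. Ring A, already brominated and without a free hydroxyl, should not compete.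

Step 2. In the peracid step, hydride migration may compete with aryl migration and deliver the benzoic acid, or the peracid may attack the electron-rich ring A. The fallback avoids peracid altogether and sets out from 1. SNAr on commercial 1-bromo-2-fluoro-3-nitrobenzene (O=[N+]([O-])c1cccc(Br)c1F; K2CO3, DMF, rt to 50 °C) should give 1-bromo-2-(2-methoxyphenoxy)-3-nitrobenzene F5. Béchamp-type reduction with Fe powder in AcOH/EtOH at 70 °C, which spares the aryl bromide, gives 3-bromo-2-(2-methoxyphenoxy)aniline F6. Diazotisation (NaNO2, aq. H2SO4, 0 °C) gives 3-bromo-2-(2-methoxyphenoxy)benzenediazonium hydrogen sulfate F7. This is run cold into a large excess of aqueous Cu(NO3)2 containing catalytic Cu2O at rt (Sandmeyer-type hydroxydediazoniation). The high concentration of divalent copper should trap the aryl radical as the phenol before it can add to ring A and close a dibenzofuran. The sequence returns to the route at 5.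

Step 1. Substitution at a carbon flanked by formyl and bromine may be slow, and during prolonged heating with base the aldehyde may be lost to disproportionation or air oxidation. The fallback uses a more robust activating group and sets out from 1. SNAr on commercial 3-bromo-2-fluorobenzonitrile (N#Cc1cccc(Br)c1F; K2CO3, DMSO, 80 °C) should give 3-bromo-2-(2-methoxyphenoxy)benzonitrile F8. Partial reduction with i-Bu2AlH (DIBAL-H, 1.2 equiv, toluene, −78 °C) stops at the N-(diisobutylaluminio)aldimine of 3-bromo-2-(2-methoxyphenoxy)benzaldehyde F9. Hydrolysis with cold aqueous HCl returns to the route at 3.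

Further compounds
F1 | step 3 | 3-bromo-2-(5-bromo-2-methoxyphenoxy)benzaldehyde | COc1ccc(Br)cc1Oc1c(Br)cccc1C=O
F2 | step 3 | 3-bromo-2-(5-bromo-2-methoxyphenoxy)phenyl formate | COc1ccc(Br)cc1Oc1c(Br)cccc1OC=O
F3 | step 3 | 3-bromo-2-(5-bromo-2-methoxyphenoxy)phenol | COc1ccc(Br)cc1Oc1c(O)cccc1Br
F4 | step 3 | 3,4-dibromo-2-(5-bromo-2-methoxyphenoxy)phenol | COc1ccc(Br)cc1Oc1c(O)ccc(Br)c1Br
F5 | step 2 | 1-bromo-2-(2-methoxyphenoxy)-3-nitrobenzene | COc1ccccc1Oc1c(Br)cccc1[N+](=O)[O-]
F6 | step 2 | 3-bromo-2-(2-methoxyphenoxy)aniline | COc1ccccc1Oc1c(N)cccc1Br
F7 | step 2 | 3-bromo-2-(2-methoxyphenoxy)benzenediazonium hydrogen sulfate | COc1ccccc1Oc1c(Br)cccc1[N+]#N.OS(=O)(=O)[O-]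
F8 | step 1 | 3-bromo-2-(2-methoxyphenoxy)benzonitrile | COc1ccccc1Oc1c(Br)cccc1C#N
F9 | step 1 | N-(diisobutylaluminio)aldimine of 3-bromo-2-(2-methoxyphenoxy)benzaldehyde | COc1ccccc1Oc1c(Br)cccc1C=N[Al](CC(C)C)CC(C)C
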